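The route rests on disconnecting the bond between the benzylic CH2 on ring A (the 3-hydroxy-5-aryloxyphenyl ring) and the neighbouring CH2 of the fourteen-carbon bridge. Because the bridge is unfunctionalised and this bond lies next to ring A, it can be carried as a styrene C=C. Ring-closing metathesis between a vinyl group on ring A and the terminal alkene of a tetradec-13-enyl chain on ring B (the hydroquinone ring) closes the 21-membered ansa ring in one operation, with the meta,meta diaryl ether as a preformed hinge. The precursor is an acyclic tri-O-benzyl diaryl ether diene; a single hydrogenation then saturates the alkene and frees all three phenols.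

Key step: step 6

Remark on the chemistry: 2,6-dibromohydroquinone is assumed to be a catalogue chemical.

**Step 1**
Reactants: 1 2,6-dibromohydroquinone (2,6-dibromobenzene-1,4-diol)
Product: 2 1,3-dibromo-2,5-bis(benzyloxy)benzene
Conditions: BnBr (2.4 equiv), K2CO3, DMF, 60 °C, under N2
Reagents that add atoms: benzyl bromide, BrCc1ccccc1
Why: Double Williamson etherification, in which K2CO3 deprotonates both phenols (the one flanked by two bromines is the more acidic and still accessible to the unhindered benzylic electrophile) and nitrogen keeps the hydroquinone from air oxidation to the quinone.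

**Step 2**
Reactants: 3 3,5-dihydroxybenzaldehyde
Product: 4 3-(benzyloxy)-5-hydroxybenzaldehyde
Conditions: BnBr (0.9 equiv), K2CO3, acetone, reflux; chromatography, diol recycled
Reagents that add atoms: benzyl bromide, BrCc1ccccc1
Why: Statistical mono-Williamson etherification of a symmetrical diphenol, where a slight deficit of benzyl bromide limits double alkylation and diol, mono-ether and bis-ether differ enough in polarity to be separated.

**Step 3**
Reactants: 2 1,3-dibromo-2,5-bis(benzyloxy)benzene; 4 3-(benzyloxy)-5-hydroxybenzaldehyde
Product: 5 3-(benzyloxy)-5-[2,5-bis(benzyloxy)-3-bromophenoxy]benzaldehyde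
Conditions: CuI (10 mol %), picolinic acid (20 mol %), K3PO4 (2 equiv), DMSO, 90 °C; 2 in excess (3 equiv), recovered
Reagents that add atoms: none
Why: Ullmann-type copper-catalysed C–O coupling of a phenoxide with an aryl bromide, for which the picolinic acid ligand suits ortho-alkoxy halides; the excess of the symmetrical dibromide should make mono-etherification the main outcome, and the aldehyde and benzyl ethers are inert to the phosphate base.

**Step 4**
Reactants: 5 3-(benzyloxy)-5-[2,5-bis(benzyloxy)-3-bromophenoxy]benzaldehyde
Product: 6 1-(benzyloxy)-3-[2,5-bis(benzyloxy)-3-bromophenoxy]-5-vinylbenzene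
Conditions: Ph3PCH3Br, KOtBu, THF, 0 °C to rt
Reagents that add atoms: methyltriphenylphosphonium bromide, C[P+](c1ccccc1)(c1ccccc1)c1ccccc1.[Br-]
Why: Wittig methylenation of the aromatic aldehyde by the non-stabilised ylide Ph3P=CH2 (oxaphosphetane formation and loss of Ph3PO), to which the aryl bromide, diaryl ether and benzyl ethers are inert at or below room temperature.

**Step 5**
Reactants: 6 1-(benzyloxy)-3-[2,5-bis(benzyloxy)-3-bromophenoxy]-5-vinylbenzene; 7 tetradeca-1,13-diene; 8 9-borabicyclo[3.3.1]nonane (9-BBN)
Product: 10 1-(benzyloxy)-3-[2,5-bis(benzyloxy)-3-(tetradec-13-en-1-yl)phenoxy]-5-vinylbenzene, via B-(tetradec-13-en-1-yl)-9-borabicyclo[3.3.1]nonane 9 (not isolated)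
Conditions: 7 (4 equiv), 9-BBN (1.3 equiv), THF, 0 °C to rt; then 6, Pd(OAc)2 (5 mol %), SPhos (10 mol %), aq. K3PO4, THF, 60 °C
Reagents that add atoms: none
Why: Anti-Markovnikov mono-hydroboration of the excess symmetrical diene gives the primary alkylborane, and its B-alkyl Suzuki–Miyaura coupling with the aryl bromide (oxidative addition, base-assisted transmetalation, reductive elimination) installs the chain; the diene excess consumes all B–H before the styrene is added, and the bulky electron-rich phosphine should overcome the ortho-benzyloxy hindrance.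

**Step 6**
Reactants: 10 1-(benzyloxy)-3-[2,5-bis(benzyloxy)-3-(tetradec-13-en-1-yl)phenoxy]-5-vinylbenzene
Product: 11 tri-O-benzyl macrocyclic alkene: the 21-membered ansa diaryl ether in which ring A (5-benzyloxy-1,3-phenylene) is joined through CH=CH–(CH2)12 to ring B (2,5-bis(benzyloxy)-1,3-phenylene) and through the ether oxygen on the other side; E alkene drawn, any Z isomer is carried on
Conditions: second-generation Grubbs catalyst [RuCl2(=CHPh)(PCy3)(SIMes)] (10 mol %), 1,4-benzoquinone (20 mol %), CH2Cl2 (1 mM), 40 °C, slow addition of 10
Reagents that add atoms: none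
Why: Ring-closing olefin metathesis by the Chauvin mechanism: the ruthenium benzylidene initiates at the unhindered terminal alkene of the chain, and the resulting alkylidene engages the vinyl group on ring A through a ruthenacyclobutane whose cycloreversion creates the C=C between the benzylic carbon of ring A and the adjacent bridge carbon and releases ethene. The closest known reaction type is the macrocyclic RCM of a styrene with a remote monosubstituted alkene, as used for cyclophanes and ansa-bridged diaryl ethers. The one ring closed is the 21-membered ansa ring (fourteen bridge carbons, three atoms of each arene and the ether oxygen), formed by end-to-end macrocyclisation of the two olefin termini that is driven by loss of ethene and helped by the meta,meta diaryl ether hinge. No stereocentre is created, and the geometry of the new alkene is irrelevant because step 7 saturates it. The selectivity needed is ring closure over acyclic diene oligomerisation and over olefin migration before closure (which would shorten the bridge); high dilution with slow addition and the 1,4-benzoquinone additive should secure it, and the benzyl ethers keep the phenols from binding ruthenium.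

**Step 7**
Reactants: 11 tri-O-benzyl macrocyclic alkene
Product: 12 target macrocycle CNP0393720.0 (21-membered diaryl ether triphenol with a saturated tetradecamethylene bridge; no stereocentre)
Conditions: H2 (1 atm), 10% Pd/C, EtOAc/MeOH, rt; work-up under argon
Reagents that add atoms: none
Why: Heterogeneous catalytic hydrogenation should saturate the disubstituted styrenyl alkene and hydrogenolyse the three benzyl aryl ethers in the same operation, while the diaryl ether and both arenes are inert; the target has no stereocentre to set.

**Compound list**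
1 | 2,6-dibromohydroquinone | Oc1cc(Br)c(O)c(Br)c1 | starting material
2 | 1,3-dibromo-2,5-bis(benzyloxy)benzene | Brc1cc(OCc2ccccc2)cc(Br)c1OCc1ccccc1 | intermediate
3 | 3,5-dihydroxybenzaldehyde | O=Cc1cc(O)cc(O)c1 | starting material
4 | 3-(benzyloxy)-5-hydroxybenzaldehyde | O=Cc1cc(O)cc(OCc2ccccc2)c1 | intermediate
5 | 3-(benzyloxy)-5-[2,5-bis(benzyloxy)-3-bromophenoxy]benzaldehyde | O=Cc1cc(OCc2ccccc2)cc(Oc2cc(OCc3ccccc3)cc(Br)c2OCc2ccccc2)c1 | intermediate
6 | 1-(benzyloxy)-3-[2,5-bis(benzyloxy)-3-bromophenoxy]-5-vinylbenzene | C=Cc1cc(OCc2ccccc2)cc(Oc2cc(OCc3ccccc3)cc(Br)c2OCc2ccccc2)c1 | intermediate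
7 | tetradeca-1,13-diene | C=CCCCCCCCCCCCC=C | starting material
8 | 9-borabicyclo[3.3.1]nonane (9-BBN) | B1C2CCCC1CCC2 | starting material
9 | B-(tetradec-13-en-1-yl)-9-borabicyclo[3.3.1]nonane (not isolated) | C=CCCCCCCCCCCCCB1C2CCCC1CCC2 | intermediate
10 | 1-(benzyloxy)-3-[2,5-bis(benzyloxy)-3-(tetradec-13-en-1-yl)phenoxy]-5-vinylbenzene | C=Cc1cc(OCc2ccccc2)cc(Oc2cc(OCc3ccccc3)cc(CCCCCCCCCCCCC=C)c2OCc2ccccc2)c1 | intermediate
11 | tri-O-benzyl macrocyclic alkene (E isomer drawn), 21-membered ring | C1C/C=C/c2cc(OCc3ccccc3)cc(c2)Oc2cc(OCc3ccccc3)cc(c2OCc2ccccc2)CCCCCCCCCC1 | intermediate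
12 | target macrocycle CNP0393720.0 | Oc1cc2cc(c1)Oc1cc(O)cc(c1O)CCCCCCCCCCCCCC2 | target

**Step count and risks**

Total step count: 7. Longest linear sequence: 6 steps (1 → 2 → 5 → 6 → 10 → 11 → 12).

Steps most likely to fail:

Step 6. Intermolecular metathesis (acyclic diene oligomerisation) may outrun ring closure, or ruthenium hydride species may migrate the terminal double bond before closure and give ring-contracted products. The fallback sets out from 10 and closes the same bond by carbonyl coupling. Both C=C bonds of 10 would be cleaved (OsO4 cat., NaIO4, 2,6-lutidine, dioxane/H2O, rt) to the dialdehyde 3-(benzyloxy)-5-[2,5-bis(benzyloxy)-3-(13-oxotridecyl)phenoxy]benzaldehyde F1. An intramolecular McMurry coupling of F1 (TiCl4, Zn, pyridine, THF, reflux, syringe-pump addition) would then join the two formyl carbons to the same alkene, coming back to the route at 11.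

Step 3. Copper insertion into the ortho-alkoxy C–Br bond may be sluggish, so that hydrodebromination and a second etherification compete. The fallback sets out from 2 and reverses the polarity of the aryl partner. One bromine–lithium exchange (n-BuLi, 1.0 equiv, THF, −78 °C) would give [2,5-bis(benzyloxy)-3-bromophenyl]lithium F2 (not isolated). Trapping with B(OiPr)3 and hydrolysis with aq. HCl would give [2,5-bis(benzyloxy)-3-bromophenyl]boronic acid F3. Oxidative Chan–Lam coupling of F3 with phenol 4 (Cu(OAc)2, pyridine, 4 Å molecular sieves, CH2Cl2, air, rt) would form the aryl–oxygen bond at room temperature and come back to the route at 5.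

Step 5. Heck-type arylation of the styrene by the arylpalladium intermediate, or protodehalogenation, may compete with slow transmetalation at the hindered, electron-rich bromide. The fallback sets out from 2 and 9 and inverts the order of fragment assembly, so that the C–C coupling is run before any styrene or diaryl ether exists. B-alkyl Suzuki–Miyaura coupling of 9 with excess 2 (Pd(OAc)2, SPhos, aq. K3PO4, THF, 60 °C) would give 1-bromo-2,5-bis(benzyloxy)-3-(tetradec-13-en-1-yl)benzene F4. Copper-catalysed etherification of F4 with 4 (CuI, picolinic acid, K3PO4, DMSO, 90 °C) would give 3-(benzyloxy)-5-[2,5-bis(benzyloxy)-3-(tetradec-13-en-1-yl)phenoxy]benzaldehyde F5. Wittig methylenation of F5 (Ph3PCH3Br, KOtBu, THF) would come back to the route at 10.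

**Further compounds**
F1 | step 6 | 3-(benzyloxy)-5-[2,5-bis(benzyloxy)-3-(13-oxotridecyl)phenoxy]benzaldehyde | O=Cc1cc(OCc2ccccc2)cc(Oc2cc(OCc3ccccc3)cc(CCCCCCCCCCCCC=O)c2OCc2ccccc2)c1
F2 | step 3 | [2,5-bis(benzyloxy)-3-bromophenyl]lithium | [Li]c1cc(OCc2ccccc2)cc(Br)c1OCc1ccccc1
F3 | step 3 | [2,5-bis(benzyloxy)-3-bromophenyl]boronic acid | OB(O)c1cc(OCc2ccccc2)cc(Br)c1OCc1ccccc1
F4 | step 5 | 1-bromo-2,5-bis(benzyloxy)-3-(tetradec-13-en-1-yl)benzene | C=CCCCCCCCCCCCCc1cc(OCc2ccccc2)cc(Br)c1OCc1ccccc1
F5 | step 5 | 3-(benzyloxy)-5-[2,5-bis(benzyloxy)-3-(tetradec-13-en-1-yl)phenoxy]benzaldehyde | O=Cc1cc(OCc2ccccc2)cc(Oc2cc(OCc3ccccc3)cc(CCCCCCCCCCCCC=C)c2OCc2ccccc2)c1
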